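The saturated ring (ring B, C5–C8 of the tetrahydronaphthalene) is disconnected as a formal [3+3] annulation. The key step exploits the 1,3-relationship between benzylic C8, acidified by the ortho carboxamide at C1, and aromatic C4a, ortho to the C4 oxygen: both are latent carbon nucleophiles of one benzene ring. In one pot, sparteine-mediated lateral lithiation–alkylation with (S)-butane-1,3-diyl ditosylate forms C7–C8 and sets C8; fluoride then frees the phenoxide, whose ortho carbon displaces the secondary tosylate with inversion, forming C4a–C5 and setting C5. The precursor is an open-chain 2-alkyl-4-silyloxybenzamide that already carries the complete side chain, built from (S)-citronellic acid.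

Key step: step 8

Assumption: BINAP in step 3 and sparteine with a tosylate electrophile in step 8 are each taken as the enantiomer that gives the drawn configuration; the sense of induction is checked in a model run.

Step 1
Reactants: 1 N,N-diethyl-4-hydroxybenzamide
Product: 2 N,N-diethyl-4-{[tri(propan-2-yl)silyl]oxy}benzamide
Conditions: TIPSCl, imidazole, DMF, 25 °C
Reagents that add atoms: chlorotri(propan-2-yl)silane (TIPSCl), CC(C)[Si](Cl)(C(C)C)C(C)C
Why: Silylation of the phenol gives a bulky aryl silyl ether that survives alkyllithium bases and does not compete with the amide as a director in the two later metalations.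

Step 2
Reactants: 3 (3S)-3,7-dimethyloct-6-enoic acid [(S)-citronellic acid]
Product: 4 (3S,6E)-8-hydroxy-3,7-dimethyloct-6-enoic acid
Conditions: SeO2 (cat.), t-BuOOH, CH2Cl2, 0 to 25 °C
Reagents that add atoms: tert-butyl hydroperoxide, CC(C)(C)OO
Why: Riley allylic oxidation (ene reaction, then [2,3]-sigmatropic shift) should hydroxylate selectively the (E)-methyl group of the trisubstituted alkene and leave the C3 stereocentre untouched.

Step 3
Reactants: 4 (3S,6E)-8-hydroxy-3,7-dimethyloct-6-enoic acid
Product: 5 (3S,7R)-8-hydroxy-3,7-dimethyloctanoic acid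
Conditions: Ru(OAc)2(BINAP) (1 mol %, enantiomer chosen to give 7R), H2 (50 bar), MeOH, 25 °C
Reagents that add atoms: none
Why: Hydroxyl-directed Noyori asymmetric hydrogenation of the (E)-2-methyl allylic alcohol should set the new C7 stereocentre (R) under control of the chiral ruthenium catalyst, independently of the remote C3 centre.

Step 4
Reactants: 5 (3S,7R)-8-hydroxy-3,7-dimethyloctanoic acid
Product: 7 (3S,7R)-8-{[tert-butyl(dimethyl)silyl]oxy}-3,7-dimethyloctanoic acid, via silyl ester 6 (not isolated)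
Conditions: TBSCl (2.2 equiv), imidazole, DMF, 25 °C; then K2CO3, MeOH–H2O
Reagents that add atoms: tert-butyl(chloro)dimethylsilane (TBSCl), CC(C)(C)[Si](C)(C)Cl
Why: Exhaustive silylation followed by selective methanolysis of the labile silyl ester protects the primary alcohol for the organolithium chemistry and frees the acid.

Step 5
Reactants: 7 (3S,7R)-8-{[tert-butyl(dimethyl)silyl]oxy}-3,7-dimethyloctanoic acid
Product: 8 1,3-dioxoisoindol-2-yl (3S,7R)-8-{[tert-butyl(dimethyl)silyl]oxy}-3,7-dimethyloctanoate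
Conditions: N-hydroxyphthalimide, DIC, DMAP (cat.), CH2Cl2, 25 °C
Reagents that add atoms: N-hydroxyphthalimide, O=C1c2ccccc2C(=O)N1O
Why: Carbodiimide (Steglich-type) esterification gives the redox-active ester for decarboxylative coupling, and because the chain is already saturated the primary radical formed from it has no alkene to cyclise onto.

Step 6
Reactants: 2 N,N-diethyl-4-{[tri(propan-2-yl)silyl]oxy}benzamide; 8 1,3-dioxoisoindol-2-yl (3S,7R)-8-{[tert-butyl(dimethyl)silyl]oxy}-3,7-dimethyloctanoate
Product: 11 2-[(2S,6R)-7-{[tert-butyl(dimethyl)silyl]oxy}-2,6-dimethylheptyl]-N,N-diethyl-4-{[tri(propan-2-yl)silyl]oxy}benzamide, via aryllithium 9 (not isolated), via arylzinc chloride 10 (not isolated)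
Conditions: s-BuLi, TMEDA, THF, −78 °C; ZnCl2; then 8, NiCl2·glyme (20 mol %), 4,4'-di-tert-butyl-2,2'-bipyridine, THF–DMF, 25 °C
Reagents that add atoms: none
Why: Amide-directed ortho-metalation, transmetalation to zinc and nickel-catalysed decarboxylative Negishi-type coupling of the redox-active ester should form the aryl–CH2 bond ortho to the amide without touching either chain stereocentre, since the radical sits on the CH2 carbon.

Step 7
Reactants: 12 (3S)-butane-1,3-diol
Product: 13 (3S)-butane-1,3-diyl bis(4-methylbenzenesulfonate)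
Conditions: TsCl, pyridine, DMAP (cat.), CH2Cl2, 0 to 25 °C
Reagents that add atoms: 4-methylbenzenesulfonyl chloride (TsCl), Cc1ccc(cc1)S(=O)(=O)Cl
Why: Sulfonylation takes place at oxygen, so the (S) configuration of the secondary carbinol carbon is retained in the 1,3-bis-electrophile.

Step 8
Reactants: 11 2-[(2S,6R)-7-{[tert-butyl(dimethyl)silyl]oxy}-2,6-dimethylheptyl]-N,N-diethyl-4-{[tri(propan-2-yl)silyl]oxy}benzamide; 13 (3S)-butane-1,3-diyl bis(4-methylbenzenesulfonate)
Product: 17 (5R,8S)-N,N-diethyl-4-hydroxy-8-[(2S,6R)-7-hydroxy-6-methylheptan-2-yl]-5-methyl-5,6,7,8-tetrahydronaphthalene-1-carboxamide, via benzylic organolithium 14 (not isolated), via open-chain secondary tosylate 15 (not isolated), via tetrabutylammonium phenoxide 16 (not isolated)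
Conditions: s-BuLi, the sparteine enantiomer that delivers (8S)-17, MTBE–pentane, −78 °C; 13, −78 °C; then TBAF (3 equiv), THF, −78 to 40 °C
Reagents that add atoms: none
Why: s-BuLi/sparteine removes a benzylic proton ortho to the amide (complex-induced lateral lithiation) and the sparteine-bound benzylic lithium 14 is alkylated by the primary tosylate of 13, forming C7–C8; fluoride then cleaves both silyl ethers and the freed phenoxide 16 attacks the secondary tosylate through its ortho carbon C4a (SN2, then tautomerisation of the dienone to the phenol), forming C4a–C5. The closest known reaction types are the sparteine-mediated asymmetric lateral lithiation–substitution of 2-alkyl tertiary benzamides with alkyl sulfonates and the base-induced ortho C-cyclisation of phenoxides carrying an ω-sulfonyloxyalkyl chain (aryl participation), run here in sequence as a formal [3+3] annulation. Ring B closes in a 6-exo-tet mode at the phenoxide ortho carbon. C8 (S) should be controlled by the chiral diamine on lithium, which is needed because the neighbouring side-chain stereocentre (methyl against a primary alkyl group) gives no useful bias, and C5 (R) by inversion of the (S)-carbinol carbon taken from (S)-butane-1,3-diol. The trans-5,8 product is also the isomer that keeps both substituents pseudoaxial, away from the peri amide and the peri oxygen, so reagent control and ring strain point the same way. The step needs C- over O-alkylation and ortho over ipso attack: closure through oxygen would need a meta-bridged eight-membered ring, the para carbon is blocked by the amide, and the first alkylation is chemoselective because the primary tosylate is far more reactive than the secondary one.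

Step 9
Reactants: 17 (5R,8S)-N,N-diethyl-4-hydroxy-8-[(2S,6R)-7-hydroxy-6-methylheptan-2-yl]-5-methyl-5,6,7,8-tetrahydronaphthalene-1-carboxamide
Product: 18 (5R,8S)-4-hydroxy-8-[(2S,6R)-7-hydroxy-6-methylheptan-2-yl]-5-methyl-5,6,7,8-tetrahydronaphthalene-1-carbaldehyde
Conditions: Cp2Zr(H)Cl (excess), THF, 25 °C; aqueous work-up
Reagents that add atoms: none
Why: Cp2Zr(H)Cl reduces tertiary amides selectively to aldehydes (hydrozirconation of the C=O, collapse on work-up), while the phenol, the alcohol and the ring stereocentres should be unaffected apart from consuming extra reagent.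

Step 10
Reactants: 18 (5R,8S)-4-hydroxy-8-[(2S,6R)-7-hydroxy-6-methylheptan-2-yl]-5-methyl-5,6,7,8-tetrahydronaphthalene-1-carbaldehyde
Product: 19 (5R,8S)-4-hydroxy-8-[(2S,6R)-7-hydroxy-6-methylheptan-2-yl]-5-methyl-5,6,7,8-tetrahydronaphthalene-1-carboxylic acid
Conditions: NaClO2, NaH2PO4, 2-methylbut-2-ene, t-BuOH–H2O, 0 to 25 °C
Reagents that add atoms: sodium chlorite, [Na+].[O-]Cl=O
Why: Pinnick oxidation converts the aryl aldehyde to the acid without touching the primary alcohol, and the alkene scavenger traps HOCl before it can chlorinate the phenol ring.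

Step 11
Reactants: 19 (5R,8S)-4-hydroxy-8-[(2S,6R)-7-hydroxy-6-methylheptan-2-yl]-5-methyl-5,6,7,8-tetrahydronaphthalene-1-carboxylic acid; 20 4-methylpent-3-enoic acid
Product: 21 (5R,8S)-4-hydroxy-5-methyl-8-[(2S,6R)-6-methyl-7-[(4-methylpent-3-enoyl)oxy]heptan-2-yl]-5,6,7,8-tetrahydronaphthalene-1-carboxylic acid (CNP0545998.1)
Conditions: Candida antarctica lipase B (immobilised), 4 Å molecular sieves, toluene–THF, 45 °C
Reagents that add atoms: none
Why: Lipase-catalysed esterification (a serine hydrolase) should acylate only the unhindered primary aliphatic hydroxyl, because such enzymes do not acylate phenols and do not take the ortho-substituted aromatic acid as acyl donor, and the neutral conditions should leave the β,γ-unsaturated ester unisomerised.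

Compound list
1 | N,N-diethyl-4-hydroxybenzamide | CCN(CC)C(=O)c1ccc(O)cc1 | starting material
2 | N,N-diethyl-4-{[tri(propan-2-yl)silyl]oxy}benzamide | CCN(CC)C(=O)c1ccc(O[Si](C(C)C)(C(C)C)C(C)C)cc1 | intermediate
3 | (3S)-3,7-dimethyloct-6-enoic acid, (S)-citronellic acid | OC(=O)C[C@@H](C)CCC=C(C)C | starting material
4 | (3S,6E)-8-hydroxy-3,7-dimethyloct-6-enoic acid | OC(=O)C[C@@H](C)CC/C=C(\C)CO | intermediate
5 | (3S,7R)-8-hydroxy-3,7-dimethyloctanoic acid | OC(=O)C[C@@H](C)CCC[C@@H](C)CO | intermediate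
6 | tert-butyl(dimethyl)silyl (3S,7R)-8-{[tert-butyl(dimethyl)silyl]oxy}-3,7-dimethyloctanoate | CC(C)(C)[Si](C)(C)OC(=O)C[C@@H](C)CCC[C@@H](C)CO[Si](C)(C)C(C)(C)C | intermediate
7 | (3S,7R)-8-{[tert-butyl(dimethyl)silyl]oxy}-3,7-dimethyloctanoic acid | OC(=O)C[C@@H](C)CCC[C@@H](C)CO[Si](C)(C)C(C)(C)C | intermediate
8 | 1,3-dioxoisoindol-2-yl (3S,7R)-8-{[tert-butyl(dimethyl)silyl]oxy}-3,7-dimethyloctanoate | O=C(ON1C(=O)c2ccccc2C1=O)C[C@@H](C)CCC[C@@H](C)CO[Si](C)(C)C(C)(C)C | intermediate
9 | [2-(diethylcarbamoyl)-5-{[tri(propan-2-yl)silyl]oxy}phenyl]lithium | CCN(CC)C(=O)c1ccc(O[Si](C(C)C)(C(C)C)C(C)C)cc1[Li] | intermediate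
10 | chlorido[2-(diethylcarbamoyl)-5-{[tri(propan-2-yl)silyl]oxy}phenyl]zinc | CCN(CC)C(=O)c1ccc(O[Si](C(C)C)(C(C)C)C(C)C)cc1[Zn]Cl | intermediate
11 | 2-[(2S,6R)-7-{[tert-butyl(dimethyl)silyl]oxy}-2,6-dimethylheptyl]-N,N-diethyl-4-{[tri(propan-2-yl)silyl]oxy}benzamide | CCN(CC)C(=O)c1ccc(O[Si](C(C)C)(C(C)C)C(C)C)cc1C[C@@H](C)CCC[C@@H](C)CO[Si](C)(C)C(C)(C)C | intermediate
12 | (3S)-butane-1,3-diol | C[C@H](O)CCO | starting material
13 | (3S)-butane-1,3-diyl bis(4-methylbenzenesulfonate) | C[C@H](OS(=O)(=O)c1ccc(C)cc1)CCOS(=O)(=O)c1ccc(C)cc1 | intermediate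
14 | benzylic organolithium of 11 (lithium on the ArCH carbon, configurationally labile, sparteine complex) | CCN(CC)C(=O)c1ccc(O[Si](C(C)C)(C(C)C)C(C)C)cc1C([Li])[C@@H](C)CCC[C@@H](C)CO[Si](C)(C)C(C)(C)C | intermediate
15 | (2S,5S,6S,10R)-11-{[tert-butyl(dimethyl)silyl]oxy}-5-[2-(diethylcarbamoyl)-5-{[tri(propan-2-yl)silyl]oxy}phenyl]-6,10-dimethylundecan-2-yl 4-methylbenzenesulfonate | CCN(CC)C(=O)c1ccc(O[Si](C(C)C)(C(C)C)C(C)C)cc1[C@@H](CC[C@H](C)OS(=O)(=O)c2ccc(C)cc2)[C@@H](C)CCC[C@@H](C)CO[Si](C)(C)C(C)(C)C | intermediate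
16 | tetrabutylammonium 4-(diethylcarbamoyl)-3-[(2S,5S,6S,10R)-11-hydroxy-6,10-dimethyl-2-{[(4-methylphenyl)sulfonyl]oxy}undecan-5-yl]phenolate | CCN(CC)C(=O)c1ccc([O-])cc1[C@@H](CC[C@H](C)OS(=O)(=O)c2ccc(C)cc2)[C@@H](C)CCC[C@@H](C)CO.CCCC[N+](CCCC)(CCCC)CCCC | intermediate
17 | (5R,8S)-N,N-diethyl-4-hydroxy-8-[(2S,6R)-7-hydroxy-6-methylheptan-2-yl]-5-methyl-5,6,7,8-tetrahydronaphthalene-1-carboxamide | OC[C@H](C)CCC[C@H](C)[C@@H]1CC[C@@H](C)c2c(O)ccc(C(=O)N(CC)CC)c21 | intermediate
18 | (5R,8S)-4-hydroxy-8-[(2S,6R)-7-hydroxy-6-methylheptan-2-yl]-5-methyl-5,6,7,8-tetrahydronaphthalene-1-carbaldehyde | OC[C@H](C)CCC[C@H](C)[C@@H]1CC[C@@H](C)c2c(O)ccc(C=O)c21 | intermediate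
19 | (5R,8S)-4-hydroxy-8-[(2S,6R)-7-hydroxy-6-methylheptan-2-yl]-5-methyl-5,6,7,8-tetrahydronaphthalene-1-carboxylic acid | OC[C@H](C)CCC[C@H](C)[C@@H]1CC[C@@H](C)c2c(O)ccc(C(=O)O)c21 | intermediate
20 | 4-methylpent-3-enoic acid | CC(C)=CCC(=O)O | starting material
21 | (5R,8S)-4-hydroxy-5-methyl-8-[(2S,6R)-6-methyl-7-[(4-methylpent-3-enoyl)oxy]heptan-2-yl]-5,6,7,8-tetrahydronaphthalene-1-carboxylic acid | CC(C)=CCC(=O)OC[C@H](C)CCC[C@H](C)[C@@H]1CC[C@@H](C)c2c(O)ccc(C(=O)O)c21 | target

Total step count: 11. Longest linear sequence: 9 steps (3 → 4 → 5 → 7 → 8 → 11 → 17 → 18 → 19 → 21, that is steps 2, 3, 4, 5, 6, 8, 9, 10, 11).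

Steps most likely to fail

Step 8. What may go wrong: fluoride-induced elimination of the secondary tosylate or sluggish ortho C-alkylation of the phenoxide, so that the ring does not close; and erosion of facial selectivity at the benzylic lithium if sparteine control is mismatched with the neighbouring stereocentre. The fallback sets out from 11 and comes back at 17, and closes the ring by hydroarylation of an alkene instead of by displacement. The same sparteine-mediated lateral lithiation of 11 (ligand enantiomer as required for F1) is quenched with but-3-en-1-yl 4-methylbenzenesulfonate to give 2-[(5S,6S,10R)-11-{[tert-butyl(dimethyl)silyl]oxy}-6,10-dimethylundec-1-en-5-yl]-N,N-diethyl-4-{[tri(propan-2-yl)silyl]oxy}benzamide F1. A Markovnikov hydroarylation under hydrogen-atom-transfer conditions ([N,N'-bis(3,5-di-tert-butylsalicylidene)cyclohexane-1,2-diaminato]cobalt, divalent cobalt, with N-fluoro-2,4,6-trimethylpyridinium tetrafluoroborate and PhSiH3) then forms the C4a–C5 bond. Here the C5 methyl should go trans to the C8 substituent under peri-strain control. This gives (5R,8S)-8-[(2S,6R)-7-{[tert-butyl(dimethyl)silyl]oxy}-6-methylheptan-2-yl]-N,N-diethyl-5-methyl-4-{[tri(propan-2-yl)silyl]oxy}-5,6,7,8-tetrahydronaphthalene-1-carboxamide F2, and TBAF in THF removes both silyl groups to give 17.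

Step 9. What may go wrong: stalled hydrozirconation of the hindered, peri-flanked amide, which is further deactivated once the para phenol is deprotonated, or partial over-reduction. The fallback sets out from 17 and comes back at 18 by full reduction and selective re-oxidation. Lithium amidotrihydroborate (LiH2N·BH3, THF) reduces the tertiary amide to the benzylic alcohol (5S,8R)-4-(hydroxymethyl)-5-[(2S,6R)-7-hydroxy-6-methylheptan-2-yl]-8-methyl-5,6,7,8-tetrahydronaphthalen-1-ol F3, and MnO2 in CH2Cl2 oxidises only the benzylic alcohol, giving 18.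

Step 6. What may go wrong: protodemetalation or slow coupling of the ortho-amido arylzinc, with the alkyl radical lost to reduction or dimerisation. The fallback sets out from 7 and 2 and comes back at 11 by a two-electron Negishi coupling with the polarity reversed. Iododecarboxylation of 7 (PhI(OAc)2, I2, visible light) gives tert-butyl{[(2R,6S)-7-iodo-2,6-dimethylheptyl]oxy}dimethylsilane F4, and zinc insertion (Zn dust, LiCl, THF) gives [(2S,6R)-7-{[tert-butyl(dimethyl)silyl]oxy}-2,6-dimethylheptyl](iodido)zinc F5. Ortho-lithiation of 2 (s-BuLi, TMEDA) and an I2 quench give N,N-diethyl-2-iodo-4-{[tri(propan-2-yl)silyl]oxy}benzamide F6. Coupling of F5 with F6 (Pd(OAc)2, 2-dicyclohexylphosphino-2',6'-dimethoxybiphenyl, THF) gives 11.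

Further compounds
F1 | step 8 | 2-[(5S,6S,10R)-11-{[tert-butyl(dimethyl)silyl]oxy}-6,10-dimethylundec-1-en-5-yl]-N,N-diethyl-4-{[tri(propan-2-yl)silyl]oxy}benzamide | CCN(CC)C(=O)c1ccc(O[Si](C(C)C)(C(C)C)C(C)C)cc1[C@@H](CCC=C)[C@@H](C)CCC[C@@H](C)CO[Si](C)(C)C(C)(C)C
F2 | step 8 | (5R,8S)-8-[(2S,6R)-7-{[tert-butyl(dimethyl)silyl]oxy}-6-methylheptan-2-yl]-N,N-diethyl-5-methyl-4-{[tri(propan-2-yl)silyl]oxy}-5,6,7,8-tetrahydronaphthalene-1-carboxamide | CC(C)(C)[Si](C)(C)OC[C@H](C)CCC[C@H](C)[C@@H]1CC[C@@H](C)c2c(O[Si](C(C)C)(C(C)C)C(C)C)ccc(C(=O)N(CC)CC)c21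
F3 | step 9 | (5S,8R)-4-(hydroxymethyl)-5-[(2S,6R)-7-hydroxy-6-methylheptan-2-yl]-8-methyl-5,6,7,8-tetrahydronaphthalen-1-ol | OC[C@H](C)CCC[C@H](C)[C@@H]1CC[C@@H](C)c2c(O)ccc(CO)c21
F4 | step 6 | tert-butyl{[(2R,6S)-7-iodo-2,6-dimethylheptyl]oxy}dimethylsilane | IC[C@@H](C)CCC[C@@H](C)CO[Si](C)(C)C(C)(C)C
F5 | step 6 | [(2S,6R)-7-{[tert-butyl(dimethyl)silyl]oxy}-2,6-dimethylheptyl](iodido)zinc | I[Zn]C[C@@H](C)CCC[C@@H](C)CO[Si](C)(C)C(C)(C)C
F6 | step 6 | N,N-diethyl-2-iodo-4-{[tri(propan-2-yl)silyl]oxy}benzamide | CCN(CC)C(=O)c1ccc(O[Si](C(C)C)(C(C)C)C(C)C)cc1I
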